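## Structural features

The target is a daucane-type hydroazulene: a cyclopentane (C1–C5) trans-fused through the C1–C5 bond to a cycloheptene (C1, C5–C10) whose only alkene is the methyl-bearing, trisubstituted C8=C9. Four stereocenters form one contiguous block around C5: the quaternary, methyl-bearing C1, the fusion methine C5, the tertiary isopropyl carbinol C4 and the acyloxy methine C6. The C1 methyl and the C4 hydroxyl lie on one face, H5 and the C6 oxygen on the other (1R,4R,5S,6S in this numbering). The fragile points are three. The tertiary C4 hydroxyl is β to C6, so any C6 ketone is an aldol open to retro-aldol cleavage and dehydration. The C8=C9 bond is β,γ to C6 and can drift into conjugation. The salicylate, with its free phenol, tolerates neither hydride nor organometallic reagents. The real difficulty is to create the all-carbon quaternary C1 in the correct absolute sense and then relay it to C4, C5 and C6 across a flexible seven-membered ring that offers little intrinsic facial bias. The feature exploited is that C8=C9 and a latent C5=C6 enol ether (the C6 oxygen) are 1,4-related in the seven-membered ring, a 1,4-cycloheptadiene retron with C1 at one terminus of a [3,3] shift. In addition, the C4 and C6 oxygens are 1,3-related through C5, so that they map onto a vinylogous ester.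

## Logic of the disconnections

24 ⇒ 22 + 23. The C6–O acyl bond is cut first because the ortho-hydroxybenzoate would survive none of the reducing or organometallic steps needed earlier. This removes the aromatic unit and leaves a diol. The forward step must acylate the secondary hydroxyl in the presence of the tertiary one and release the phenol in the same operation.

22 ⇒ 21. The C6–H bond is cut so that C6 becomes a ketone. Its configuration can then be derived from C4 by internal hydride delivery, which removes one stereocenter. The forward step requires that the tertiary C4 hydroxyl carries the hydride to the face it occupies.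

21 ⇒ 19 ⇒ 18 ⇒ 17. The C5–H bond, and then the C4–O and C5–O bonds of an epoxide, are cut. The aldol-type C4 hydroxyl is thereby traced to an α,β-epoxy ketone and further to a hydroxyl-directed epoxidation of a tetrasubstituted C4=C5 alkene. Two stereocenters collapse into one directing carbinol at C6. The forward steps require that this carbinol lies on the face of the C1 methyl, and that protonation at C5 after reductive opening gives the trans ring fusion.

17 ⇒ 15 ⇒ 14 ⇒ 13. The C–H bonds of the C8 methyl are traced to the C–O bonds of an ester, and the C6–H bond to an enone carbonyl. The ester is the acceptor group the carbenoid chemistry needs, and the hydride steps that remove it also create the directing C6 carbinol. The result is an enone ester with a single stereocenter. The forward steps need reagent control in the ketone reduction and selective removal of the primary allylic oxygen next to a secondary one.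

13 ⇒ 11 (through 12). The C4–isopropyl bond is cut with 1,3-transposition of the carbonyl, because the C4/C6 dioxygenation of 11 is a vinylogous ester. This removes the isopropyl group and reaches the direct annulation product. The nucleophile must attack the vinylogous ester carbonyl and not the C8 ester, and the acid step must not move C8=C9.

11 ⇒ 4 + 9 (through 10). The C1–C10 and C7–C8 bonds are cut, the retro-Cope/retro-cyclopropanation of a 1,4-cycloheptadiene. A bicyclic compound with a quaternary stereocenter falls apart into two achiral fragments. The forward step must be site-, diastereo- and enantioselective in the cyclopropanation and must form a quaternary carbon in the [3,3] shift.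

4 ⇒ 2 + 3, and 2 ⇒ 1. The sp2–sp2 bond C5–C6 is cut, and then the C–I bond. The diene is traced to a commercial enone and a commercial stannane. The acid-labile dienol ether must be handled without acid.

9 ⇒ 7 ⇒ 6 ⇒ 5. The vinyl C=C bond is traced to dehydration of a carbinol and the diazo group to diazo transfer onto an active methylene. This gives a commodity β-keto ester. Since 9 is thermally labile it must be made last and used at once.

## Other disconnections considered

Alternative 1: The cut is the C4–C5 bond of the five-membered ring. It leads back to the monocyclic α-diazo ketone A1, a cycloheptenone whose quaternary C1 carries the silyloxy-isopropyl side chain. In the forward sense Rh2(OAc)4 (divalent rhodium) generates a carbenoid at C5 that inserts into the tertiary C4–H bond with retention, giving the bicyclic silyl ether A2.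
- In favour: the C4 configuration can be set in an open chain by a reliable asymmetric carbonyl reaction and carried through unchanged, and the α-oxygenated C–H bond is electronically activated. A2 is one desilylation from the ketol 21. The end game is therefore equal to the chosen plan, and control of C4 is better because no epoxidation/reductive-opening detour is needed.
- Against: C1 needs its own asymmetric step and must be matched with C4. The diazo group has to be placed at the hindered C5 next to quaternary C1, although C7 is the more accessible and more acidic α-position. The C–H bond to be attacked is crowded by the isopropyl and silyl groups, and insertion at the isopropyl methine and Wolff rearrangement compete.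
- Comparison: this step forms one bond and one ring and no quaternary center, against two bonds, one ring and C1 in the chosen key step. Upstream it is longer and linear, and downstream it is equal.

Alternative 2: The cut is the C9–C10 bond. The precursor A3 is a cyclopentane that already carries all four stereocenters, a Z-vinyl iodide at C9 and a neopentyl iodide at C10. In the forward sense NiBr2·glyme with 4,4′-di-tert-butyl-2,2′-bipyridine and Zn couples the two carbon–iodine termini reductively and closes the seven-membered ring to the bis-silyl ether A4.
- In favour: the conditions are mild and tolerate silyl ethers. No C6 ketone appears late, so alkene migration, retro-aldol cleavage and C5 epimerisation cannot arise, which is better than the chosen plan on that point. A4 is only desilylation and acylation from the target, an end game that is equal or shorter.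
- Against: the ring closure creates no stereocenter, so quaternary C1 and the C4/C5/C6 array must all be built on the cyclopentane by separate means. A geometrically pure trisubstituted Z-vinyl iodide is required. Hydrodehalogenation and intermolecular coupling compete with a seven-membered closure at a congested neopentyl carbon.
- Comparison: the chosen key step makes the ring, two bonds and C1 from two simple achiral partners, while here the stereochemical burden rests entirely on a long precursor synthesis. The overall step count should be higher, although the late stage is more robust.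

Key step: step 6

Assumption: the face selectivity of dirhodium prolinate vinylcarbenoids toward the 1,1-disubstituted enol ether of 4 is taken to follow the model for terminal alkenes (alkenyl substituent syn to the carbenoid vinyl group). On that model Rh2(S-DOSP)4, i.e. Rh2[(S)-N-(4-dodecylphenylsulfonyl)prolinate]4, leads to 10. Rh2(R-DOSP)4 would replace it if a configurational check on 11 showed the opposite sense.

## Route

Step 1
Reactants: 1 3-methylcyclopent-2-en-1-one
Product: 2 2-iodo-3-methylcyclopent-2-en-1-one
Conditions: I2, pyridine, CH2Cl2, 0 °C → rt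
Reagents that add atoms: iodine, II
Why: Johnson-type α-iodination: pyridine adds reversibly to the β-carbon, the enolate is iodinated and pyridine is expelled, so iodine is placed only at C2 of the enone.

Step 2
Reactants: 2 2-iodo-3-methylcyclopent-2-en-1-one; 3 tributyl(1-ethoxyvinyl)stannane
Product: 4 2-(1-ethoxyvinyl)-3-methylcyclopent-2-en-1-one
Conditions: Pd(PPh3)4 (5 mol %, zerovalent palladium), CuI (10 mol %), DMF, 60 °C
Reagents that add atoms: none
Why: Stille coupling of an α-iodoenone, a fast oxidative-addition partner, with CuI accelerating transmetalation; the dienol ether should survive if chromatographed on Et3N-deactivated silica.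

Step 3
Reactants: 5 methyl acetoacetate
Product: 6 methyl 2-diazo-3-oxobutanoate
Conditions: p-ABSA, Et3N, MeCN, 0 °C → rt
Reagents that add atoms: 4-acetamidobenzenesulfonyl azide (p-ABSA), CC(=O)Nc1ccc(cc1)S(=O)(=O)N=[N+]=[N-]
Why: Regitz diazo transfer to the doubly activated methylene; the sulfonamide by-product is removed by filtration.

Step 4
Reactants: 6 methyl 2-diazo-3-oxobutanoate
Product: 7 methyl 2-diazo-3-hydroxybutanoate (racemic)
Conditions: NaBH4, MeOH, 0 °C
Reagents that add atoms: none
Why: Borohydride reduces the ketone only, since the ester and the acceptor-stabilised diazo group are inert at 0 °C; the new carbinol center is removed in step 5.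

Step 5
Reactants: 7 methyl 2-diazo-3-hydroxybutanoate
Product: 9 methyl 2-diazobut-3-enoate, via dichlorophosphate ester 8 (not isolated)
Conditions: POCl3, Et3N, CH2Cl2, 0 °C → rt; cold pentane filtration, used at once
Reagents that add atoms: none
Why: Dehydration by O-phosphorylation and amine-induced elimination toward the methyl group; the vinyl diazo ester is kept cold and dilute because it cyclises slowly to a pyrazole.

Step 6
Reactants: 4 2-(1-ethoxyvinyl)-3-methylcyclopent-2-en-1-one; 9 methyl 2-diazobut-3-enoate
Product: 11 methyl (8aR)-4-ethoxy-8a-methyl-3-oxo-1,2,3,5,8,8a-hexahydroazulene-6-carboxylate, via cis-divinylcyclopropane 10 (not isolated)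
Conditions: Rh2(S-DOSP)4 (1 mol %, divalent rhodium), 2,2-dimethylbutane/PhMe, −78 °C → rt, slow addition of 9 (2 equiv); then PhMe, 110 °C
Reagents that add atoms: none
Why: The catalyst extrudes N2 from 9 to give an electrophilic rhodium-bound vinylcarbene, which cyclopropanates the terminal C6=C7 enol-ether alkene of 4 (new bonds C6–C8 and C7–C8) to give 10. Warming then drives a [3,3] sigmatropic (Cope) shift of this cis-divinylcyclopropane through a boat transition state, breaking C6–C8 and joining C1 to C10. The closest known reaction type is the tandem cyclopropanation/Cope rearrangement (formal 4+3 annulation) of dirhodium vinylcarbenoids with 2-oxygenated 1,3-dienes. The seven-membered ring therefore closes by a concerted, strain-releasing pericyclic ring expansion of the three-membered ring, not by a polar or radical end-to-end cyclisation. The only new stereocenter, quaternary C1, is controlled by the chiral prolinate ligands, which select the enantioface of C6=C7; the C6 and C8 configurations of 10 are then transferred to C1 because the boat geometry fixes which face of C5=C1 meets C10. Site selectivity between the two alkenes of 4 is secured by the donor ethoxy group on the terminal alkene, the C5=C1 bond being tetrasubstituted and deactivated by the ketone. The cis arrangement of the two alkenyl groups follows from the preference of donor/acceptor carbenoids to place the alkene substituent syn to the vinyl group, and a trans isomer should equilibrate on heating because C6–C8 is a donor–acceptor bond. Heating is needed only because the C1 methyl must point toward the cyclopropane methylene in the boat.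

Step 7
Reactants: 11 methyl (8aR)-4-ethoxy-8a-methyl-3-oxo-1,2,3,5,8,8a-hexahydroazulene-6-carboxylate
Product: 13 methyl (8aR)-3-isopropyl-8a-methyl-4-oxo-1,2,4,5,8,8a-hexahydroazulene-6-carboxylate, via tertiary carbinol 12 (not isolated)
Conditions: i-PrMgCl, CeCl3, THF, −78 °C; then 1 M HCl, THF, 0 °C
Reagents that add atoms: isopropylmagnesium chloride, CC(C)[Mg]Cl; water, O
Why: Stork–Danheiser sequence: the weakly basic organocerium reagent adds 1,2 to the vinylogous ester carbonyl (C4) while the less electrophilic C8 ester is left alone at −78 °C. Cold aqueous acid then ionises the tertiary allylic carbinol with help from the enol-ether oxygen, and water capture with loss of ethanol gives the transposed C4=C5–C6 enone; the C4 center of 12 is erased.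

Step 8
Reactants: 13 methyl (8aR)-3-isopropyl-8a-methyl-4-oxo-1,2,4,5,8,8a-hexahydroazulene-6-carboxylate
Product: 14 methyl (4R,8aR)-4-hydroxy-3-isopropyl-8a-methyl-1,2,4,5,8,8a-hexahydroazulene-6-carboxylate
Conditions: (S)-1-methyl-3,3-diphenyltetrahydro-1H,3H-pyrrolo[1,2-c][1,3,2]oxazaborole (0.3 equiv), catecholborane, PhMe, −78 → −40 °C
Reagents that add atoms: none
Why: Corey–Bakshi–Shibata reduction: the oxazaborolidine differentiates the fully substituted alkenyl arm (C5, large) from the C7 methylene (small) and should deliver hydride so that the C6 hydroxyl (6R) lies on the face of the C1 methyl. Catecholborane leaves the ester and both alkenes untouched.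

Step 9
Reactants: 14 methyl (4R,8aR)-4-hydroxy-3-isopropyl-8a-methyl-1,2,4,5,8,8a-hexahydroazulene-6-carboxylate
Product: 15 (4R,8aR)-6-(hydroxymethyl)-3-isopropyl-8a-methyl-1,2,4,5,8,8a-hexahydroazulen-4-ol
Conditions: i-Bu2AlH (4 equiv), CH2Cl2, −78 → 0 °C; aq. KNaC4H4O6
Reagents that add atoms: none
Why: 1,2-Reduction of the conjugated ester to the primary allylic alcohol by the aluminium hydride; with C6 already a carbinol, no ketone or acidic C7 methylene is left to interfere.

Step 10
Reactants: 15 (4R,8aR)-6-(hydroxymethyl)-3-isopropyl-8a-methyl-1,2,4,5,8,8a-hexahydroazulen-4-ol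
Product: 17 (4R,8aR)-3-isopropyl-6,8a-dimethyl-1,2,4,5,8,8a-hexahydroazulen-4-ol, via primary allylic mesylate 16 (not isolated)
Conditions: MsCl (1.05 equiv), Et3N, THF, −40 °C; then LiBHEt3, −40 → 0 °C
Reagents that add atoms: none
Why: The unhindered primary allylic hydroxyl is sulfonylated much faster than the secondary one, which is flanked by a tetrasubstituted alkene; direct SN2 displacement by the borohydride then turns CH2OMs into the C8 methyl without moving C8=C9.

Step 11
Reactants: 17 (4R,8aR)-3-isopropyl-6,8a-dimethyl-1,2,4,5,8,8a-hexahydroazulen-4-ol
Product: 18 (3R,3aS,4R,8aR)-3,3a-epoxy-3-isopropyl-6,8a-dimethyl-1,2,3,3a,4,5,8,8a-octahydroazulen-4-ol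
Conditions: VO(acac)2 (5 mol %), t-BuOOH, CH2Cl2, 0 °C
Reagents that add atoms: tert-butyl hydroperoxide, CC(C)(C)OO
Why: Vanadium-catalysed hydroxyl-directed epoxidation: the peroxide bound to the vanadate ester of the C6 hydroxyl is delivered to the C4=C5 face on which that hydroxyl lies, setting the C4–O bond on the face of the C1 methyl. The allylic tetrasubstituted alkene should react well ahead of the merely homoallylic C8=C9.

Step 12
Reactants: 18 (3R,3aS,4R,8aR)-3,3a-epoxy-3-isopropyl-6,8a-dimethyl-1,2,3,3a,4,5,8,8a-octahydroazulen-4-ol
Product: 19 (3R,3aR,8aR)-3,3a-epoxy-3-isopropyl-6,8a-dimethyl-2,3,3a,5,8,8a-hexahydroazulen-4(1H)-one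
Conditions: 1,1,1-triacetoxy-1,1-dihydro-1,2-benziodoxol-3(1H)-one (Dess–Martin periodinane), NaHCO3, CH2Cl2, 0 °C → rt
Reagents that add atoms: none
Why: Buffered Dess–Martin oxidation of the secondary carbinol, mild enough to leave the acid-sensitive tetrasubstituted epoxide and the β,γ-alkene in place; the C6 center has served its directing purpose and is removed.

Step 13
Reactants: 19 (3R,3aR,8aR)-3,3a-epoxy-3-isopropyl-6,8a-dimethyl-2,3,3a,5,8,8a-hexahydroazulen-4(1H)-one
Product: 21 (3R,3aR,8aR)-3-hydroxy-3-isopropyl-6,8a-dimethyl-2,3,3a,5,8,8a-hexahydroazulen-4(1H)-one, via samarium enolate 20 (not isolated)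
Conditions: SmI2 (2.5 equiv), THF/MeOH, −90 °C; pH 7 buffer
Reagents that add atoms: none
Why: Reduction of an α,β-epoxy ketone by SmI2: the ketyl expels the Cα–O bond at C5, a second electron gives the enolate and methanol protonates it, while the C4–O bond is untouched. The trans-fused C5 epimer is expected because it keeps C6 away from the isopropyl group and allows a hydrogen bond from the C4 hydroxyl to the ketone.

Step 14
Reactants: 21 (3R,3aR,8aR)-3-hydroxy-3-isopropyl-6,8a-dimethyl-2,3,3a,5,8,8a-hexahydroazulen-4(1H)-one
Product: 22 (3R,3aS,4S,8aR)-3-isopropyl-6,8a-dimethyl-1,2,3,3a,4,5,8,8a-octahydroazulene-3,4-diol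
Conditions: Me4NBH(OAc)3, MeCN/AcOH (1:1), −30 → −20 °C
Reagents that add atoms: none
Why: Evans–Saksena directed reduction: acetate exchange ties the hydride to the C4 oxygen and it is delivered intramolecularly to the C6 carbonyl from the face of that oxygen, placing the new hydroxyl on the opposite face as the target requires. The reagent is too weak to reduce the ketone without this tether.

Step 15
Reactants: 22 (3R,3aS,4S,8aR)-3-isopropyl-6,8a-dimethyl-1,2,3,3a,4,5,8,8a-octahydroazulene-3,4-diol; 23 2,2-dimethyl-4H-1,3-benzodioxin-4-one
Product: 24 (3R,3aS,4S,8aR)-3-hydroxy-3-isopropyl-6,8a-dimethyl-1,2,3,3a,4,5,8,8a-octahydroazulen-4-yl 2-hydroxybenzoate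
Conditions: NaN(SiMe3)2 (1.1 equiv), THF, −20 °C → rt; then AcOH
Reagents that add atoms: none
Why: Alkoxide transesterification of a salicylic acid acetonide: the secondary C6 alkoxide attacks the acyl carbon and the expelled hemiketal loses acetone to reveal the phenoxide, so the ester and the free phenol arise together. The tertiary C4 alkoxide is too hindered to compete.

## Compound list

1 | 3-methylcyclopent-2-en-1-one | CC1=CC(=O)CC1 | starting material
2 | 2-iodo-3-methylcyclopent-2-en-1-one | CC1=C(I)C(=O)CC1 | intermediate
3 | tributyl(1-ethoxyvinyl)stannane | CCCC[Sn](CCCC)(CCCC)C(=C)OCC | starting material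
4 | 2-(1-ethoxyvinyl)-3-methylcyclopent-2-en-1-one | CCOC(=C)C1=C(C)CCC1=O | intermediate
5 | methyl acetoacetate | COC(=O)CC(C)=O | starting material
6 | methyl 2-diazo-3-oxobutanoate | COC(=O)C(=[N+]=[N-])C(C)=O | intermediate
7 | methyl 2-diazo-3-hydroxybutanoate (racemic) | COC(=O)C(=[N+]=[N-])C(C)O | intermediate
8 | methyl 2-diazo-3-(dichlorophosphoryloxy)butanoate (racemic, not isolated) | COC(=O)C(=[N+]=[N-])C(C)OP(Cl)(Cl)=O | intermediate
9 | methyl 2-diazobut-3-enoate | COC(=O)C(=[N+]=[N-])C=C | intermediate
10 | methyl (1S,2R)-2-ethoxy-2-(2-methyl-5-oxocyclopent-1-en-1-yl)-1-vinylcyclopropane-1-carboxylate (vinyl and cyclopentenyl cis; not isolated) | COC(=O)[C@]1(C=C)C[C@@]1(OCC)C2=C(C)CCC2=O | intermediate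
11 | methyl (8aR)-4-ethoxy-8a-methyl-3-oxo-1,2,3,5,8,8a-hexahydroazulene-6-carboxylate | COC(=O)C1=CC[C@@]2(C)CCC(=O)C2=C(OCC)C1 | intermediate
12 | methyl (8aR)-4-ethoxy-3-hydroxy-3-isopropyl-8a-methyl-1,2,3,5,8,8a-hexahydroazulene-6-carboxylate (C3 epimers, not isolated) | COC(=O)C1=CC[C@@]2(C)CCC(O)(C(C)C)C2=C(OCC)C1 | intermediate
13 | methyl (8aR)-3-isopropyl-8a-methyl-4-oxo-1,2,4,5,8,8a-hexahydroazulene-6-carboxylate | COC(=O)C1=CC[C@@]2(C)CCC(C(C)C)=C2C(=O)C1 | intermediate
14 | methyl (4R,8aR)-4-hydroxy-3-isopropyl-8a-methyl-1,2,4,5,8,8a-hexahydroazulene-6-carboxylate | COC(=O)C1=CC[C@@]2(C)CCC(C(C)C)=C2[C@H](O)C1 | intermediate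
15 | (4R,8aR)-6-(hydroxymethyl)-3-isopropyl-8a-methyl-1,2,4,5,8,8a-hexahydroazulen-4-ol | OCC1=CC[C@@]2(C)CCC(C(C)C)=C2[C@H](O)C1 | intermediate
16 | [(4R,8aR)-4-hydroxy-3-isopropyl-8a-methyl-1,2,4,5,8,8a-hexahydroazulen-6-yl]methyl methanesulfonate (not isolated) | CS(=O)(=O)OCC1=CC[C@@]2(C)CCC(C(C)C)=C2[C@H](O)C1 | intermediate
17 | (4R,8aR)-3-isopropyl-6,8a-dimethyl-1,2,4,5,8,8a-hexahydroazulen-4-ol | CC1=CC[C@@]2(C)CCC(C(C)C)=C2[C@H](O)C1 | intermediate
18 | (3R,3aS,4R,8aR)-3,3a-epoxy-3-isopropyl-6,8a-dimethyl-1,2,3,3a,4,5,8,8a-octahydroazulen-4-ol (epoxide oxygen, C4 hydroxyl of the ring and C8a methyl on one face) | CC1=CC[C@@]2(C)CC[C@]3(C(C)C)O[C@]23[C@H](O)C1 | intermediate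
19 | (3R,3aR,8aR)-3,3a-epoxy-3-isopropyl-6,8a-dimethyl-2,3,3a,5,8,8a-hexahydroazulen-4(1H)-one | CC1=CC[C@@]2(C)CC[C@]3(C(C)C)O[C@]23C(=O)C1 | intermediate
20 | diiodosamarium enolate of 21 (trivalent samarium, not isolated) | CC1=CC[C@@]2(C)CC[C@@](O)(C(C)C)C2=C(O[Sm](I)I)C1 | intermediate
21 | (3R,3aR,8aR)-3-hydroxy-3-isopropyl-6,8a-dimethyl-2,3,3a,5,8,8a-hexahydroazulen-4(1H)-one (trans-fused) | CC1=CC[C@@]2(C)CC[C@@](O)(C(C)C)[C@@H]2C(=O)C1 | intermediate
22 | (3R,3aS,4S,8aR)-3-isopropyl-6,8a-dimethyl-1,2,3,3a,4,5,8,8a-octahydroazulene-3,4-diol | CC1=CC[C@@]2(C)CC[C@@](O)(C(C)C)[C@@H]2[C@@H](O)C1 | intermediate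
23 | 2,2-dimethyl-4H-1,3-benzodioxin-4-one | CC1(C)OC(=O)c2ccccc2O1 | starting material
24 | (3R,3aS,4S,8aR)-3-hydroxy-3-isopropyl-6,8a-dimethyl-1,2,3,3a,4,5,8,8a-octahydroazulen-4-yl 2-hydroxybenzoate | CC1=CC[C@@]2(C)CC[C@@](O)(C(C)C)[C@@H]2[C@@H](OC(=O)c2ccccc2O)C1 | target

## Step count and least certain steps

Total: 15 steps. Longest linear sequence: 13 steps (from 5 through steps 3–15); the branch from 1 (steps 1 and 2) joins at step 6.

Step 6 (key step). The most likely failure is loss of enantiomeric purity. The face discrimination of the catalyst for a 1,1-disubstituted enol ether is less assured than for terminal alkenes, and 10 may reopen heterolytically across its donor–acceptor C6–C8 bond at the temperature the hindered Cope shift needs. Reaction of the carbenoid through its vinylogous terminus, which leads to five-membered rings, may also lower the yield. Fallback: the stereocontrol is moved from the annulation to the later reduction. Setting out from 4 and 9, the annulation is run with achiral Rh2(O2CC7H15)4 (divalent rhodium), which should give 10 together with the mirror-image cyclopropane F1, and after heating 11 together with the (8aS)-vinylogous ester F2. Step 7 applied to this racemate passes through 12 and the (8aS)-carbinol F3, and gives 13 together with the (8aS)-enone F4. The oxazaborolidine reduction of step 8 is reagent-controlled and should turn the two enantiomers into diastereomers, 14 and the (4R,8aS)-alcohol F5. These are separated by chromatography, and the route is rejoined at 14.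

Step 7. Three processes threaten it: β-hydride transfer or enolisation by the branched organometallic in place of addition, attack on the C8 ester, and acid-promoted migration of C8=C9 into conjugation through the doubly activated C7 methylene. Fallback: setting out from 11, the sp2 nucleophile isopropenylmagnesium bromide with CeCl3 is used. It is less basic, less hindered and has no comparable β-hydride pathway. It should give the isopropenyl carbinol F6, and brief cold acid then gives the isopropenyl dienone F7. Hydrogenation of the 1,1-disubstituted alkene alone with RhCl(PPh3)3 (monovalent rhodium) and H2 returns to the route at 13.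

Step 10. Sulfonylation may not stop at the primary hydroxyl; activation of the secondary allylic hydroxyl would lead to ionisation and elimination, and some hydride may be delivered in the SN2′ sense. Fallback: setting out from 14, the secondary hydroxyl is protected with Et3SiCl and imidazole as the silyl ether ester F8. Reduction with i-Bu2AlH gives the silyl ether alcohol F9. Mesylation to the silyl ether mesylate F10 and displacement with LiBHEt3 give the silyl ether F11, and Bu4NF returns to the route at 17.

Step 11. The vanadium peroxide may oxidise the hindered allylic alcohol to the enone and not epoxidise it. The Lewis-acidic metal may also trigger rearrangement of the tetrasubstituted epoxy alcohol, and face control weakens if the hydroxyl lies close to the alkene plane. Fallback: setting out from 17, the alcohol is oxidised on purpose with MnO2 to the enone F12. This is epoxidised nucleophilically (t-BuOOH, DBU, Weitz–Scheffer type), rejoining the route at 19. The face selectivity then rests on substrate bias and would need to be verified.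

Step 13. Protonation of enolate 20 may occur from the wrong face and give the cis-fused C5 epimer, and the aldolate may undergo β-elimination or retro-aldol cleavage if it warms before quenching. Fallback: control is changed from kinetic to thermodynamic. Setting out from 19, the reduction is quenched cold. If the cis-fused ketol F13 is obtained, it is isolated and equilibrated with DBU in CH2Cl2 toward the trans-fused isomer, which places C6 away from the isopropyl group, and the route is rejoined at 21.

Step 15. Acyl transfer to the hindered secondary alkoxide may be slow, so that base-induced decomposition of 23 or of the product competes. Fallback: a two-stage acylation with a masked phenol. Setting out from 22, 2-acetoxybenzoyl chloride with pyridine and 4-(dimethylamino)pyridine should give the acetylsalicylate F14. Selective aminolysis of the phenolic acetate with pyrrolidine then gives 24.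

## Further compounds

F1 | step 6 | methyl (1R,2S)-2-ethoxy-2-(2-methyl-5-oxocyclopent-1-en-1-yl)-1-vinylcyclopropane-1-carboxylate (enantiomer of 10) | COC(=O)[C@@]1(C=C)C[C@]1(OCC)C2=C(C)CCC2=O
F2 | step 6 | methyl (8aS)-4-ethoxy-8a-methyl-3-oxo-1,2,3,5,8,8a-hexahydroazulene-6-carboxylate (enantiomer of 11) | COC(=O)C1=CC[C@]2(C)CCC(=O)C2=C(OCC)C1
F3 | step 6 | methyl (8aS)-4-ethoxy-3-hydroxy-3-isopropyl-8a-methyl-1,2,3,5,8,8a-hexahydroazulene-6-carboxylate (C3 epimers) | COC(=O)C1=CC[C@]2(C)CCC(O)(C(C)C)C2=C(OCC)C1
F4 | step 6 | methyl (8aS)-3-isopropyl-8a-methyl-4-oxo-1,2,4,5,8,8a-hexahydroazulene-6-carboxylate (enantiomer of 13) | COC(=O)C1=CC[C@]2(C)CCC(C(C)C)=C2C(=O)C1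
F5 | step 6 | methyl (4R,8aS)-4-hydroxy-3-isopropyl-8a-methyl-1,2,4,5,8,8a-hexahydroazulene-6-carboxylate | COC(=O)C1=CC[C@]2(C)CCC(C(C)C)=C2[C@H](O)C1
F6 | step 7 | methyl (8aR)-4-ethoxy-3-hydroxy-8a-methyl-3-(prop-1-en-2-yl)-1,2,3,5,8,8a-hexahydroazulene-6-carboxylate (C3 epimers) | COC(=O)C1=CC[C@@]2(C)CCC(O)(C(C)=C)C2=C(OCC)C1
F7 | step 7 | methyl (8aR)-8a-methyl-4-oxo-3-(prop-1-en-2-yl)-1,2,4,5,8,8a-hexahydroazulene-6-carboxylate | COC(=O)C1=CC[C@@]2(C)CCC(C(C)=C)=C2C(=O)C1
F8 | step 10 | methyl (4R,8aR)-3-isopropyl-8a-methyl-4-(triethylsilyloxy)-1,2,4,5,8,8a-hexahydroazulene-6-carboxylate | COC(=O)C1=CC[C@@]2(C)CCC(C(C)C)=C2[C@H](O[Si](CC)(CC)CC)C1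
F9 | step 10 | [(4R,8aR)-3-isopropyl-8a-methyl-4-(triethylsilyloxy)-1,2,4,5,8,8a-hexahydroazulen-6-yl]methanol | OCC1=CC[C@@]2(C)CCC(C(C)C)=C2[C@H](O[Si](CC)(CC)CC)C1
F10 | step 10 | [(4R,8aR)-3-isopropyl-8a-methyl-4-(triethylsilyloxy)-1,2,4,5,8,8a-hexahydroazulen-6-yl]methyl methanesulfonate | CS(=O)(=O)OCC1=CC[C@@]2(C)CCC(C(C)C)=C2[C@H](O[Si](CC)(CC)CC)C1
F11 | step 10 | triethyl{[(4R,8aR)-3-isopropyl-6,8a-dimethyl-1,2,4,5,8,8a-hexahydroazulen-4-yl]oxy}silane | CC1=CC[C@@]2(C)CCC(C(C)C)=C2[C@H](O[Si](CC)(CC)CC)C1
F12 | step 11 | (8aR)-3-isopropyl-6,8a-dimethyl-1,2,8,8a-tetrahydroazulen-4(5H)-one | CC1=CC[C@@]2(C)CCC(C(C)C)=C2C(=O)C1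
F13 | step 13 | (3R,3aS,8aR)-3-hydroxy-3-isopropyl-6,8a-dimethyl-2,3,3a,5,8,8a-hexahydroazulen-4(1H)-one (cis-fused C3a epimer of 21) | CC1=CC[C@@]2(C)CC[C@@](O)(C(C)C)[C@H]2C(=O)C1
F14 | step 15 | (3R,3aS,4S,8aR)-3-hydroxy-3-isopropyl-6,8a-dimethyl-1,2,3,3a,4,5,8,8a-octahydroazulen-4-yl 2-acetoxybenzoate | CC1=CC[C@@]2(C)CC[C@@](O)(C(C)C)[C@@H]2[C@@H](OC(=O)c2ccccc2OC(C)=O)C1
A1 | alternative 1 | 2-diazo-3-[4-(tert-butyldimethylsilyloxy)-5-methylhexyl]-3,6-dimethylcyclohept-5-en-1-one with the C1 and C4 configurations of the target | CC1=CC[C@@](C)(CC[C@@H](O[Si](C)(C)C(C)(C)C)C(C)C)C(=[N+]=[N-])C(=O)C1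
A2 | alternative 1 | C4-silylated bicyclic ketol (C5 unassigned) | CC1=CC[C@@]2(C)CC[C@@](O[Si](C)(C)C(C)(C)C)(C(C)C)C2C(=O)C1
A3 | alternative 2 | cyclopentane bearing the Z-vinyl iodide side chain and the neopentyl iodide, both hydroxyls as triethylsilyl ethers | I/C=C(/C)C[C@H](O[Si](CC)(CC)CC)[C@@H]1[C@@](C)(CI)CC[C@@]1(O[Si](CC)(CC)CC)C(C)C
A4 | alternative 2 | bis(triethylsilyl) ether of 22 | CC1=CC[C@@]2(C)CC[C@@](O[Si](CC)(CC)CC)(C(C)C)[C@@H]2[C@@H](O[Si](CC)(CC)CC)C1
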